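Assumption: the biosynthesis is taken as nerolidyl diphosphate → 1,7-closure to the cycloheptenyl cation → 6,10-closure to the cyclopentane with capture at the isopropyl-bearing carbon, then oxidation of ring CH2 groups; ring positions below use azulene numbering, and the target is the cis-fused (3R,3aR,4S,8aS) isomer of the given SMILES.

**Retrosynthetic overview**
1. Target 14 ⇐ ester 13 by late allylic C–H oxidation at C8; 13 ⇐ diol 11 by acylation of the secondary hydroxyl.
2. 11 ⇐ cycloheptadienyl ketone 7: the cyclopentane is closed last (C3–C3a bond) by a ketyl–olefin radical cyclization, the open-shell counterpart of the cation–olefin closure, with oxygen captured at C4 in the same operation.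
3. 7 ⇐ acyclic bis-epoxide 3: the seven-membered ring is closed first (C8–C8a bond) by a titanocene-mediated 7-endo radical cyclization with loss of the allylic acetate, mirroring ionisation and 1,7-closure of nerolidyl diphosphate.
4. 3 ⇐ (E)-nerolidol 1, which supplies all fifteen skeletal carbons; one Shi epoxidation sets the absolute configuration.

**Route**

Step 1
Reactants: 1 (6E)-nerolidol (racemic at C3)
Product: 2 (6E)-3,7,11-trimethyldodeca-1,6,10-trien-3-yl acetate
Conditions: Ac2O, Et3N, DMAP (cat.), CH2Cl2, 25–40 °C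
Reagents that add atoms: acetic anhydride, CC(=O)OC(C)=O
Why: DMAP-catalysed acylation of the tertiary allylic alcohol installs the acetate that later leaves as the diphosphate does in the biosynthesis; no stereocentre is set, and the racemic C3 is erased in step 3.

Step 2
Reactants: 2 (6E)-nerolidyl acetate
Product: 3 (6R,7R,10R)-6,7:10,11-diepoxy-3,7,11-trimethyldodec-1-en-3-yl acetate (both C3 epimers)
Conditions: D-fructose-derived Shi ketone (0.6 equiv), Oxone (2KHSO5·KHSO4·K2SO4), K2CO3, Bu4NHSO4, MeCN/dimethoxymethane/aq. Na2B4O7 buffer, 0 °C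
Reagents that add atoms: potassium peroxymonosulfate (oxidant in Oxone), [K+].[O-]S(=O)(=O)OO
Why: Shi asymmetric epoxidation (chiral dioxirane, spiro transition state) oxidises only the two electron-rich trisubstituted olefins and sets (6R,7R) and (10R), while the monosubstituted vinyl group is left alone.

Step 3
Reactants: 3 bis-epoxide
Product: 5 (1R,2R)-2-[(3R)-3-hydroxy-4-methylpent-4-en-1-yl]-2,5-dimethylcyclohept-4-en-1-ol, via bis(trimethylsilyl) ether 4 (not isolated)
Conditions: Cp2TiCl2 (0.3 equiv), Mn dust, Me3SiCl, 2,4,6-collidine, THF, 25 °C; then 2 M HCl, THF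
Reagents that add atoms: chlorotrimethylsilane, C[Si](C)(C)Cl (silyl groups of 4; none remain in 5)
Why: Titanocene-catalysed radical epoxide opening, in which Cp2TiCl (trivalent titanium made in the flask) opens the 6,7-epoxide to the tertiary radical that closes 7-endo-trig onto the vinyl terminus and, after reduction to the alkyltitanium, expels acetate to give the ring olefin; the quaternary centre forms trans to the bulky titanoxy group (both pseudo-equatorial, minor epimer removed by chromatography), and the terminal epoxide is isomerised in the same pot to the isopropenyl carbinol by β-hydrogen abstraction.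

Step 4
Reactants: 5 cycloheptenol with isopropenyl carbinol side chain
Product: 6 1-[(1R,7R)-7-hydroxy-1,4-dimethylcyclohept-3-en-1-yl]-4-methylpentan-3-one
Conditions: CpRu(PPh3)2Cl (5 mol %), Et3NHPF6 (10 mol %), 1,4-dioxane, 100 °C
Reagents that add atoms: none
Why: Ruthenium-catalysed redox isomerisation of an allylic alcohol converts only the isopropenyl carbinol into the isopropyl ketone, because the ring alcohol is not allylic and the ring olefin carries no carbinol; no stereocentre is formed.

Step 5
Reactants: 6 hydroxy ketone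
Product: 7 1-[(1R)-1,5-dimethylcyclohepta-2,5-dien-1-yl]-4-methylpentan-3-one
Conditions: Burgess reagent (MeO2CN–SO2NEt3 inner salt), toluene, 70 °C
Reagents that add atoms: none
Why: Burgess dehydration (syn elimination of the sulfamate ester) can only take a hydrogen from the ring CH2 on one side because the other neighbour is quaternary, so the 2,5-diene forms without a cationic shift; the carbinol centre is erased and the quaternary carbon stays as the only stereocentre.

Step 6
Reactants: 7 cycloheptadienyl ketone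
Product: 9 (3R,3aR,8aR)-6,8a-dimethyl-3-(propan-2-yl)-1,2,3,3a,4,5,8,8a-octahydroazulene-3,4-diol (both C4 epimers), via disamarium alkyl alkoxide 8 (not isolated)
Conditions: SmI2 (4.5 equiv), HMPA, THF, 0 °C; then dry O2, –78 to 0 °C; aq. Na2S2O3
Reagents that add atoms: samarium diiodide, I[Sm]I; dioxygen, O=O
Why: Samarium diiodide ketyl–olefin radical cyclization (5-exo) in which the ketyl adds to the ring olefin from the face of its tether (cis ring fusion) with the bulky O–Sm group turned away from the ring (C3 hydroxyl trans to C4, cis to H-3a and the angular methyl), after which the secondary radical is reduced to the alkylsamarium and oxygenated by O2; the C4 configuration does not matter because step 7 erases it.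

Step 7
Reactants: 9 diol (C4 epimers)
Product: 10 (3R,3aS,8aR)-3-hydroxy-6,8a-dimethyl-3-(propan-2-yl)-2,3,3a,5,8,8a-hexahydroazulen-4(1H)-one
Conditions: Dess–Martin periodinane, CH2Cl2, 0 to 25 °C
Reagents that add atoms: none
Why: Dess–Martin oxidation acts only on the secondary alcohol (the tertiary one cannot be oxidised) and brings both C4 epimers to one β-hydroxy ketone.

Step 8
Reactants: 10 β-hydroxy ketone
Product: 11 (3R,3aR,4S,8aR)-6,8a-dimethyl-3-(propan-2-yl)-1,2,3,3a,4,5,8,8a-octahydroazulene-3,4-diol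
Conditions: Me4NBH(OAc)3, MeCN/AcOH (1:1), –30 °C
Reagents that add atoms: none
Why: Evans–Saksena hydroxyl-directed reduction, in which the tertiary alcohol binds the triacetoxyborohydride and delivers hydride to the convex face of the ketone, giving the 1,3-anti diol with the new hydroxyl cis to the C3a–C3 bond (4S).

Step 9
Reactants: 11 anti-diol; 12 4-methoxybenzoyl chloride
Product: 13 (3R,3aR,4S,8aR)-3-hydroxy-6,8a-dimethyl-3-(propan-2-yl)-1,2,3,3a,4,5,8,8a-octahydroazulen-4-yl 4-methoxybenzoate
Conditions: Et3N, DMAP, CH2Cl2, 25 to 40 °C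
Reagents that add atoms: 4-methoxybenzoyl chloride, COc1ccc(cc1)C(Cl)=O
Why: DMAP-catalysed acylation (nucleophilic catalysis) esterifies the secondary hydroxyl and leaves the hindered tertiary one free; configuration at C4 is retained.

Step 10
Reactants: 13 ester
Product: 14 (3R,3aR,4S,8aS)-3-hydroxy-6,8a-dimethyl-8-oxo-3-(propan-2-yl)-1,2,3,3a,4,5,8,8a-octahydroazulen-4-yl 4-methoxybenzoate (target)
Conditions: CrO3, 3,5-dimethylpyrazole, CH2Cl2, –20 °C
Reagents that add atoms: chromium trioxide, O=[Cr](=O)=O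
Why: Allylic C–H oxidation with hexavalent chromium (CrO3–3,5-dimethylpyrazole) attacks the ring CH2 next to the olefinic CH (C8), as in the Δ5-steroid to 7-ketone case, while the other allylic CH2 (C5) is deactivated by the neighbouring acyloxy group; no stereocentre changes.

**Compound list**
1 | (6E)-3,7,11-trimethyldodeca-1,6,10-trien-3-ol, (E)-nerolidol, racemic | C=CC(C)(O)CC/C=C(\C)CCC=C(C)C | starting material
2 | (6E)-3,7,11-trimethyldodeca-1,6,10-trien-3-yl acetate | C=CC(C)(OC(C)=O)CC/C=C(\C)CCC=C(C)C | intermediate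
3 | (6R,7R,10R)-6,7:10,11-diepoxy-3,7,11-trimethyldodec-1-en-3-yl acetate, both C3 epimers | C=CC(C)(OC(C)=O)CC[C@H]1O[C@]1(C)CC[C@H]1OC1(C)C | intermediate
4 | bis(trimethylsilyl) ether of 5 | C=C(C)[C@H](O[Si](C)(C)C)CC[C@]1(C)CC=C(C)CC[C@H]1O[Si](C)(C)C | intermediate
5 | (1R,2R)-2-[(3R)-3-hydroxy-4-methylpent-4-en-1-yl]-2,5-dimethylcyclohept-4-en-1-ol (ring OH cis to the ring methyl at the quaternary carbon) | C=C(C)[C@H](O)CC[C@]1(C)CC=C(C)CC[C@H]1O | intermediate
6 | 1-[(1R,7R)-7-hydroxy-1,4-dimethylcyclohept-3-en-1-yl]-4-methylpentan-3-one | CC(C)C(=O)CC[C@]1(C)CC=C(C)CC[C@H]1O | intermediate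
7 | 1-[(1R)-1,5-dimethylcyclohepta-2,5-dien-1-yl]-4-methylpentan-3-one | CC(C)C(=O)CC[C@]1(C)CC=C(C)CC=C1 | intermediate
8 | cis-fused azulene with C4–SmI2 and C3–O–SmI2 (trivalent samarium at both sites) | I[Sm](I)C1CC(C)=CC[C@@]2(C)CC[C@@](O[Sm](I)I)(C(C)C)[C@@H]12 | intermediate
9 | (3R,3aR,8aR)-6,8a-dimethyl-3-(propan-2-yl)-1,2,3,3a,4,5,8,8a-octahydroazulene-3,4-diol, both C4 epimers | OC1CC(C)=CC[C@@]2(C)CC[C@@](O)(C(C)C)[C@@H]12 | intermediate
10 | (3R,3aS,8aR)-3-hydroxy-6,8a-dimethyl-3-(propan-2-yl)-2,3,3a,5,8,8a-hexahydroazulen-4(1H)-one | O=C1CC(C)=CC[C@@]2(C)CC[C@@](O)(C(C)C)[C@@H]12 | intermediate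
11 | (3R,3aR,4S,8aR)-6,8a-dimethyl-3-(propan-2-yl)-1,2,3,3a,4,5,8,8a-octahydroazulene-3,4-diol | O[C@H]1CC(C)=CC[C@@]2(C)CC[C@@](O)(C(C)C)[C@@H]12 | intermediate
12 | 4-methoxybenzoyl chloride | COc1ccc(cc1)C(Cl)=O | starting material
13 | (3R,3aR,4S,8aR)-3-hydroxy-6,8a-dimethyl-3-(propan-2-yl)-1,2,3,3a,4,5,8,8a-octahydroazulen-4-yl 4-methoxybenzoate | COc1ccc(C(=O)O[C@H]2CC(C)=CC[C@@]3(C)CC[C@@](O)(C(C)C)[C@@H]23)cc1 | intermediate
14 | (3R,3aR,4S,8aS)-3-hydroxy-6,8a-dimethyl-8-oxo-3-(propan-2-yl)-1,2,3,3a,4,5,8,8a-octahydroazulen-4-yl 4-methoxybenzoate | COc1ccc(C(=O)O[C@H]2CC(C)=CC(=O)[C@@]3(C)CC[C@@](O)(C(C)C)[C@@H]23)cc1 | target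

**Totals**
Total steps: 10. Longest linear sequence: 10 (fully linear from 1).

**Three steps most likely to fail**

Step 3. Two epoxides must be handled by one titanocene catalyst, the 7-endo closure competes with premature radical termination, and the diastereoselectivity of the closure decides the enantiopurity of 7. The fallback sets out from 2 and comes back at 6; it makes the ketone by a cationic route first, so the radical step has a single epoxide. N-Bromosuccinimide in aqueous THF attacks the terminal olefin selectively and gives the bromohydrin (6E)-10-bromo-11-hydroxy-3,7,11-trimethyldodeca-1,6-dien-3-yl acetate F1. K2CO3 in methanol closes it to (6E)-10,11-epoxy-3,7,11-trimethyldodeca-1,6-dien-3-yl acetate F2. A Meinwald rearrangement with catalytic Bi(OTf)3 (a 1,2-hydride shift) gives the isopropyl ketone (6E)-3,7,11-trimethyl-10-oxododeca-1,6-dien-3-yl acetate F3. Shi epoxidation of the one remaining trisubstituted olefin gives (6R,7R)-6,7-epoxy-3,7,11-trimethyl-10-oxododec-1-en-3-yl acetate F4. The same titanocene-catalysed 7-endo closure then gives the silyl ether 4-methyl-1-[(1R,7R)-1,4-dimethyl-7-(trimethylsilyloxy)cyclohept-3-en-1-yl]pentan-3-one F5, and acidic work-up gives 6 without the ruthenium step.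

Step 6. The ketyl closure creates a congested C3–C3a bond, and the C4–samarium bond may be protonated before dioxygen captures it. The fallback sets out from 7 and comes back at 9; it separates ring closure from oxygenation. The cyclization is run as before but quenched with iodine, giving the iodide (3R,8aR)-4-iodo-6,8a-dimethyl-3-(propan-2-yl)-1,2,3,3a,4,5,8,8a-octahydroazulen-3-ol F6. A tin-mediated radical chain under air (Bu3SnH, dry air, toluene, then PPh3) replaces iodine by hydroxyl through the C4 radical and its hydroperoxide, giving 9.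

Step 10. Oxidation could also occur at the other allylic CH2 or at the vinylic methyl. The fallback sets out from 13 and comes back at 14; it moves the oxygen in by an ene reaction and a 1,3-transposition instead of direct C–H oxidation. Photo-oxygenation (O2, tetraphenylporphyrin, visible light; Schenck ene reaction) takes a hydrogen from C8 and gives the tertiary allylic hydroperoxide (3R,3aR,4S)-3-hydroxy-6-hydroperoxy-6,8a-dimethyl-3-(propan-2-yl)-1,2,3,3a,4,5,6,8a-octahydroazulen-4-yl 4-methoxybenzoate F7. PPh3 reduces it to the tertiary allylic alcohol (3R,3aR,4S)-3,6-dihydroxy-6,8a-dimethyl-3-(propan-2-yl)-1,2,3,3a,4,5,6,8a-octahydroazulen-4-yl 4-methoxybenzoate F8. Pyridinium chlorochromate (C5H5NH[CrO3Cl], Babler–Dauben oxidative transposition) then gives the enone 14.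

**Further compounds**
F1 | step 3 | (6E)-10-bromo-11-hydroxy-3,7,11-trimethyldodeca-1,6-dien-3-yl acetate | C=CC(C)(OC(C)=O)CC/C=C(\C)CCC(Br)C(C)(C)O
F2 | step 3 | (6E)-10,11-epoxy-3,7,11-trimethyldodeca-1,6-dien-3-yl acetate | C=CC(C)(OC(C)=O)CC/C=C(\C)CCC1OC1(C)C
F3 | step 3 | (6E)-3,7,11-trimethyl-10-oxododeca-1,6-dien-3-yl acetate | C=CC(C)(OC(C)=O)CC/C=C(\C)CCC(=O)C(C)C
F4 | step 3 | (6R,7R)-6,7-epoxy-3,7,11-trimethyl-10-oxododec-1-en-3-yl acetate | C=CC(C)(OC(C)=O)CC[C@H]1O[C@]1(C)CCC(=O)C(C)C
F5 | step 3 | 4-methyl-1-[(1R,7R)-1,4-dimethyl-7-(trimethylsilyloxy)cyclohept-3-en-1-yl]pentan-3-one | CC(C)C(=O)CC[C@]1(C)CC=C(C)CC[C@H]1O[Si](C)(C)C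
F6 | step 6 | (3R,8aR)-4-iodo-6,8a-dimethyl-3-(propan-2-yl)-1,2,3,3a,4,5,8,8a-octahydroazulen-3-ol, cis-fused | IC1CC(C)=CC[C@@]2(C)CC[C@@](O)(C(C)C)[C@@H]12
F7 | step 10 | (3R,3aR,4S)-3-hydroxy-6-hydroperoxy-6,8a-dimethyl-3-(propan-2-yl)-1,2,3,3a,4,5,6,8a-octahydroazulen-4-yl 4-methoxybenzoate | COc1ccc(C(=O)O[C@H]2CC(C)(OO)C=C[C@@]3(C)CC[C@@](O)(C(C)C)[C@@H]23)cc1
F8 | step 10 | (3R,3aR,4S)-3,6-dihydroxy-6,8a-dimethyl-3-(propan-2-yl)-1,2,3,3a,4,5,6,8a-octahydroazulen-4-yl 4-methoxybenzoate | COc1ccc(C(=O)O[C@H]2CC(C)(O)C=C[C@@]3(C)CC[C@@](O)(C(C)C)[C@@H]23)cc1
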